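**Retrosynthetic overview**

- The target comes from its 3,3',4'-tri-O-benzyl ether by one final hydrogenolysis.
- The C5–O bond is made last on ring A by a proposed carbonyl-directed C5–H magnesiation, borylation and oxidation of the fully protected flavonol (the new step). This avoids a pentaoxygenated arene and any selective demethylation.
- Ring C and its 3-OH come from a 2'-hydroxychalcone by Algar–Flynn–Oyamada oxidative cyclisation, which is viable because the chalcone has no 6'-substituent.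
- The chalcone comes from a ring A acetophenone and a ring B aldehyde by Claisen–Schmidt condensation. The acetophenone comes from 2,3,4-trimethoxybenzaldehyde by Dakin oxidation and Fries acylation.
- Ring order: rings A and B are bought as benzene rings; ring C is the only ring formed (step 4).

Assumption: the target is planar and has no stereocentre, so "single enantiomer" is met by the constitution alone and no asymmetric step is needed.

**Route**

Step 1
Reactants: 1 2,3,4-trimethoxybenzaldehyde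
Product: 3 2,3,4-trimethoxyphenol, via 2,3,4-trimethoxyphenyl formate 2 (not isolated)
Conditions: 30% aq. H2O2 (1.3 equiv), H2SO4 (cat.), MeOH, rt
Reagents that add atoms: hydrogen peroxide, OO
Why: Dakin oxidation (Baeyer–Villiger type): the electron-rich aryl group migrates to peroxide oxygen and the formate 2 is methanolysed in the same pot.

Step 2
Reactants: 3 2,3,4-trimethoxyphenol
Product: 5 1-(2-hydroxy-3,4,5-trimethoxyphenyl)ethan-1-one, via 2,3,4-trimethoxyphenyl acetate 4 (not isolated)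
Conditions: Ac2O (1.1 equiv), BF3·OEt2 (as solvent), 0 → 90 °C; then H2O
Reagents that add atoms: acetic anhydride, CC(=O)OC(C)=O
Why: O-acetylation then Fries rearrangement; the para position is blocked by OMe, so the acetyl group moves to the only free ortho carbon and the chelated o-hydroxy ketone is the thermodynamic product.

Step 3
Reactants: 5 1-(2-hydroxy-3,4,5-trimethoxyphenyl)ethan-1-one; 6 3,4-bis(benzyloxy)benzaldehyde
Product: 7 (E)-3-[3,4-bis(benzyloxy)phenyl]-1-(2-hydroxy-3,4,5-trimethoxyphenyl)prop-2-en-1-one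
Conditions: KOH (3 equiv), EtOH, rt, 24 h; then aq. HCl
Reagents that add atoms: none
Why: Claisen–Schmidt aldol condensation; E1cB dehydration of the aldol gives the conjugated E-alkene, and benzyl and methyl ethers are inert to base.

Step 4
Reactants: 7 (E)-3-[3,4-bis(benzyloxy)phenyl]-1-(2-hydroxy-3,4,5-trimethoxyphenyl)prop-2-en-1-one
Product: 9 2-[3,4-bis(benzyloxy)phenyl]-3-hydroxy-6,7,8-trimethoxy-4H-chromen-4-one, via racemic trans-dihydroflavonol 8 (not isolated)
Conditions: 30% aq. H2O2 (4 equiv), NaOH (aq., 4 equiv), MeOH/THF, 0 °C → rt; then aq. HCl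
Reagents that add atoms: hydrogen peroxide, OO
Why: Algar–Flynn–Oyamada reaction: alkaline peroxide oxygenates the enone and the phenoxide closes the six-membered ring (no 6'-substituent, so aurone formation is not favoured), and racemic 8 is dehydrogenated by further peroxide so its two stereocentres vanish.

Step 5
Reactants: 9 2-[3,4-bis(benzyloxy)phenyl]-3-hydroxy-6,7,8-trimethoxy-4H-chromen-4-one
Product: 10 3-(benzyloxy)-2-[3,4-bis(benzyloxy)phenyl]-6,7,8-trimethoxy-4H-chromen-4-one
Conditions: BnBr (1.3 equiv), K2CO3 (2 equiv), DMF, 60 °C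
Reagents that add atoms: benzyl bromide, BrCc1ccccc1
Why: Williamson ether synthesis on the only free hydroxyl; it removes the acidic 3-OH before the amide base of step 6, and all three benzyl groups leave together in step 7.

Step 6
Reactants: 10 3-(benzyloxy)-2-[3,4-bis(benzyloxy)phenyl]-6,7,8-trimethoxy-4H-chromen-4-one
Product: 13 3-(benzyloxy)-2-[3,4-bis(benzyloxy)phenyl]-5-hydroxy-6,7,8-trimethoxy-4H-chromen-4-one, via C5-chloromagnesio flavone 11 (not isolated), via C5-dimethoxyboryl flavone 12 (not isolated)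
Conditions: TMPMgCl·LiCl (TMP = 2,2,6,6-tetramethylpiperidin-1-yl; 1.5 equiv), THF, −20 → 0 °C; B(OMe)3 (3 equiv), −20 °C → rt; then 30% aq. H2O2, 0 °C → rt; aqueous work-up
Reagents that add atoms: hydrogen peroxide, OO (the C5 oxygen of 13); trimethyl borate, COB(OC)OC (the B(OMe)2 group of 12 only); TMPMgCl·LiCl, CC1(C)CCCC(C)(C)N1[Mg]Cl.[Li]Cl (the MgCl group of 11 only)
Why: Proposed new method: the pyranone carbonyl, held coplanar with ring A, binds the magnesium amide and delivers the hindered, non-nucleophilic base through a five-membered chelate to C5–H, which is the only hydrogen on ring A and is further acidified by the adjacent 6-methoxy group; C2 and C3, the positions normally metalated in chromones, are blocked, the ring B hydrogens have no coordinating group within reach, and the chelated arylmagnesium 11 is trapped by B(OMe)3 and oxidised by a 1,2-aryl shift from boron to peroxide oxygen to give the phenol at the metalated carbon; the closest known reaction type is directed ortho-magnesiation of aryl esters and ketones with TMP-magnesium amides followed by borylation–oxidation, together with C2/C3 metalation of chromones, whereas carbonyl-directed C5–H metalation of a flavone has not been shown.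

Step 7
Reactants: 13 3-(benzyloxy)-2-[3,4-bis(benzyloxy)phenyl]-5-hydroxy-6,7,8-trimethoxy-4H-chromen-4-one
Product: 14 2-(3,4-dihydroxyphenyl)-3,5-dihydroxy-6,7,8-trimethoxy-4H-chromen-4-one (3,5,3',4'-tetrahydroxy-6,7,8-trimethoxyflavone)
Conditions: H2 (1 atm), 10% Pd/C, THF/MeOH, rt
Reagents that add atoms: none
Why: Catalytic hydrogenolysis cleaves the three benzyl ethers, while the methyl ethers and the tetrasubstituted vinylogous-ester double bond of ring C are inert under these conditions.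

**Compound list**

1 | 2,3,4-trimethoxybenzaldehyde | COc1ccc(C=O)c(OC)c1OC | starting material
2 | 2,3,4-trimethoxyphenyl formate | COc1ccc(OC=O)c(OC)c1OC | intermediate
3 | 2,3,4-trimethoxyphenol | COc1ccc(O)c(OC)c1OC | intermediate
4 | 2,3,4-trimethoxyphenyl acetate | COc1ccc(OC(C)=O)c(OC)c1OC | intermediate
5 | 1-(2-hydroxy-3,4,5-trimethoxyphenyl)ethan-1-one | CC(=O)c1cc(OC)c(OC)c(OC)c1O | intermediate
6 | 3,4-bis(benzyloxy)benzaldehyde | O=Cc1ccc(OCc2ccccc2)c(OCc2ccccc2)c1 | starting material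
7 | (E)-3-[3,4-bis(benzyloxy)phenyl]-1-(2-hydroxy-3,4,5-trimethoxyphenyl)prop-2-en-1-one | COc1cc(C(=O)/C=C/c2ccc(OCc3ccccc3)c(OCc3ccccc3)c2)c(O)c(OC)c1OC | intermediate
8 | (2R*,3R*)-2-[3,4-bis(benzyloxy)phenyl]-3-hydroxy-6,7,8-trimethoxy-2,3-dihydro-4H-chromen-4-one (racemic trans; one enantiomer drawn) | COc1cc2c(c(OC)c1OC)O[C@H](c1ccc(OCc3ccccc3)c(OCc3ccccc3)c1)[C@@H](O)C2=O | intermediate
9 | 2-[3,4-bis(benzyloxy)phenyl]-3-hydroxy-6,7,8-trimethoxy-4H-chromen-4-one | COc1cc2c(=O)c(O)c(-c3ccc(OCc4ccccc4)c(OCc4ccccc4)c3)oc2c(OC)c1OC | intermediate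
10 | 3-(benzyloxy)-2-[3,4-bis(benzyloxy)phenyl]-6,7,8-trimethoxy-4H-chromen-4-one | COc1cc2c(=O)c(OCc3ccccc3)c(-c3ccc(OCc4ccccc4)c(OCc4ccccc4)c3)oc2c(OC)c1OC | intermediate
11 | [3-(benzyloxy)-2-[3,4-bis(benzyloxy)phenyl]-6,7,8-trimethoxy-4-oxo-4H-chromen-5-yl]magnesium chloride (LiCl complex) | COc1c([Mg]Cl)c2c(=O)c(OCc3ccccc3)c(-c3ccc(OCc4ccccc4)c(OCc4ccccc4)c3)oc2c(OC)c1OC | intermediate
12 | dimethyl [3-(benzyloxy)-2-[3,4-bis(benzyloxy)phenyl]-6,7,8-trimethoxy-4-oxo-4H-chromen-5-yl]boronate | COc1c(B(OC)OC)c2c(=O)c(OCc3ccccc3)c(-c3ccc(OCc4ccccc4)c(OCc4ccccc4)c3)oc2c(OC)c1OC | intermediate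
13 | 3-(benzyloxy)-2-[3,4-bis(benzyloxy)phenyl]-5-hydroxy-6,7,8-trimethoxy-4H-chromen-4-one | COc1c(O)c2c(=O)c(OCc3ccccc3)c(-c3ccc(OCc4ccccc4)c(OCc4ccccc4)c3)oc2c(OC)c1OC | intermediate
14 | 2-(3,4-dihydroxyphenyl)-3,5-dihydroxy-6,7,8-trimethoxy-4H-chromen-4-one | COc1c(OC)c(O)c2c(=O)c(O)c(-c3ccc(O)c(O)c3)oc2c1OC | target

**Step count and risk**

Total step count: 7. Longest linear sequence: 7 steps (1 → 3 → 5 → 7 → 9 → 10 → 13 → 14; aldehyde 6 is bought).

The three steps most likely to fail:

Step 6 (the proposed new step). The risks are incomplete or mis-directed metalation and attack on the pyranone. The fallback uses known chemistry, sets out from 9 and comes back to the route at 14. Hydrogenolysis of 9 (H2, 10% Pd/C, THF/MeOH) gives 2-(3,4-dihydroxyphenyl)-3-hydroxy-6,7,8-trimethoxy-4H-chromen-4-one F1. Ac2O in pyridine then gives 4-(3-acetoxy-6,7,8-trimethoxy-4-oxo-4H-chromen-2-yl)-1,2-phenylene diacetate F2, whose acyl groups tolerate acid and oxidant. Ruthenium-catalysed, ketone-directed C5–H oxygenation, which is known for flavones ([RuCl2(p-cymene)]2 cat., PhI(OCOCF3)2, CF3CO2H/(CF3CO)2O, 80 °C), gives 3-acetoxy-2-(3,4-diacetoxyphenyl)-6,7,8-trimethoxy-4-oxo-4H-chromen-5-yl trifluoroacetate F3. Aqueous work-up hydrolyses this to 4-(3-acetoxy-5-hydroxy-6,7,8-trimethoxy-4-oxo-4H-chromen-2-yl)-1,2-phenylene diacetate F4. Methanolysis of the three acetates (HCl, MeOH, 50 °C) gives 14.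

Step 4 (Algar–Flynn–Oyamada). The risks are aurone formation and moderate yield. The fallback sets out from 7 and comes back at 9, separating ring closure from oxygenation. Oxidative cyclisation of 7 with catalytic iodine in DMSO at 120 °C gives 2-[3,4-bis(benzyloxy)phenyl]-6,7,8-trimethoxy-4H-chromen-4-one F5. Epoxidation with dimethyldioxirane (acetone/CH2Cl2, 0 °C) gives racemic 2-[3,4-bis(benzyloxy)phenyl]-2,3-epoxy-6,7,8-trimethoxychroman-4-one F6. Catalytic p-TsOH in CH2Cl2 opens the epoxide and tautomerises the product to 9.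

Step 2 (Fries acylation). The risks are acylation at the other free ring carbon and partial demethylation by hot BF3. The fallback sets out from 3 and comes back at 5, building the acetyl group in stages at the ortho position only. Ortho-formylation of 3 (MgCl2, Et3N, paraformaldehyde, MeCN, reflux) gives 2-hydroxy-3,4,5-trimethoxybenzaldehyde F7. MeMgBr (2.2 equiv, THF, 0 °C) gives racemic 2-(1-hydroxyethyl)-4,5,6-trimethoxyphenol F8. Oxidation of the benzylic alcohol with MnO2 in CH2Cl2 gives 5.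

**Further compounds**

F1 | step 6 | 2-(3,4-dihydroxyphenyl)-3-hydroxy-6,7,8-trimethoxy-4H-chromen-4-one | COc1cc2c(=O)c(O)c(-c3ccc(O)c(O)c3)oc2c(OC)c1OC
F2 | step 6 | 4-(3-acetoxy-6,7,8-trimethoxy-4-oxo-4H-chromen-2-yl)-1,2-phenylene diacetate | COc1cc2c(=O)c(OC(C)=O)c(-c3ccc(OC(C)=O)c(OC(C)=O)c3)oc2c(OC)c1OC
F3 | step 6 | 3-acetoxy-2-(3,4-diacetoxyphenyl)-6,7,8-trimethoxy-4-oxo-4H-chromen-5-yl trifluoroacetate | COc1c(OC(=O)C(F)(F)F)c2c(=O)c(OC(C)=O)c(-c3ccc(OC(C)=O)c(OC(C)=O)c3)oc2c(OC)c1OC
F4 | step 6 | 4-(3-acetoxy-5-hydroxy-6,7,8-trimethoxy-4-oxo-4H-chromen-2-yl)-1,2-phenylene diacetate | COc1c(O)c2c(=O)c(OC(C)=O)c(-c3ccc(OC(C)=O)c(OC(C)=O)c3)oc2c(OC)c1OC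
F5 | step 4 | 2-[3,4-bis(benzyloxy)phenyl]-6,7,8-trimethoxy-4H-chromen-4-one | COc1cc2c(=O)cc(-c3ccc(OCc4ccccc4)c(OCc4ccccc4)c3)oc2c(OC)c1OC
F6 | step 4 | racemic 2-[3,4-bis(benzyloxy)phenyl]-2,3-epoxy-6,7,8-trimethoxychroman-4-one (one enantiomer drawn) | COc1cc2C(=O)[C@H]3O[C@@]3(c3ccc(OCc4ccccc4)c(OCc4ccccc4)c3)Oc2c(OC)c1OC
F7 | step 2 | 2-hydroxy-3,4,5-trimethoxybenzaldehyde | COc1cc(C=O)c(O)c(OC)c1OC
F8 | step 2 | racemic 2-(1-hydroxyethyl)-4,5,6-trimethoxyphenol | COc1cc(C(C)O)c(O)c(OC)c1OC
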